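The data stem from a simulated flask with constants of no real substance; noise was put on by code.

Sunday's run charged twice the second end groups of Thursday's, yet its last link reading is 47% against 33%.

| flask | first end groups | second end groups | protic impurity | remark | time |
|---|---|---|---|---|---|
| Sunday's | 0.0050 M | 1 equiv | 2.5 mM | run made earlier |  |
| Monday's | 0.0034 M | 1 equiv | 2.5 mM | run made earlier |  |
| Wednesday's | 0.0075 M | 1 equiv | 2.5 mM | run made earlier |  |
| Thursday's | 0.0050 M | 0.50 equiv | 2.5 mM | run made earlier |  |
| spring | 0.0050 M | 1.00 equiv (fed, over 3.0 min) | 2.50 mM | all else is in the flask from the start; the feed brings no volume worth counting | 5.0 min |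
| autumn | 0.0050 M (fed, over 3.0 min) | 1.00 equiv | 2.50 mM | all else is in the flask from the start; the feed brings no volume worth counting | 5.0 min |
| winter | 0.0050 M | 1.00 equiv | 2.50 mM | everything together at the start | 5.0 min |
| summer | 0.0050 M | 1.00 equiv (in portions, 4, over 3.0 min) | 2.50 mM | first portion at the start, last at 3.0 min | 5.0 min |

| run | time / min | links / % | first end groups / % |
|---|---|---|---|
| Sunday's | 0.417 | 40 | 12 |
| Sunday's | 0.833 | 43 | 5 |
| Sunday's | 1.33 | 48 | 7 |
| Sunday's | 2.50 | 46 | 0 |
| Sunday's | 5.00 | 47 | 4 |
| Monday's | 0.500 | 25 | 6 |
| Monday's | 0.833 | 22 | 3 |
| Monday's | 1.50 | 28 | 0 |
| Monday's | 3.00 | 23 | 0 |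
| Monday's | 6.00 | 27 | 1 |
| Wednesday's | 1.33 | 59 | 1 |
| Wednesday's | 2.50 | 63 | 0 |
| Wednesday's | 4.00 | 62 | 0 |
| Wednesday's | 5.00 | 67 | 0 |
| Wednesday's | 6.00 | 61 | 1 |
| Thursday's | 0.500 | 26 | 16 |
| Thursday's | 1.50 | 32 | 16 |
| Thursday's | 3.00 | 35 | 14 |
| Thursday's | 4.00 | 30 | 12 |
| Thursday's | 6.00 | 33 | 11 |

(standard deviation of a reading: 2 percentage points)

- the flask that comes out highest in amount of links, in percent of the first end groups charged, or "all alike" when all lie within 1.5 percentage points (spring / autumn / winter / summer / all alike)
- links at the end, in percent of the first end groups charged, spring
- links at the end, in percent of the first end groups charged, autumn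
- links at the end, in percent of the first end groups charged, winter
- links at the end, in percent of the first end groups charged, summer



Two chemists read these runs. The balancer counts. The impurity is 0.500 of the charge of first end groups; by this view it takes that fraction within the first reading, the remainder pairs up, and Sunday's links agree.

The timekeeper starts from Thursday's run instead. There 0.50 equiv of second end groups went in; links read 32% at 1.50 min and 33% at the end, though first end groups still read 11%. Her number, taken from the last link reading of that run and so carrying its scatter, is 66.0%: the link share, the fraction of the charged second end groups that ends as links, which is the yield on that reagent. About a third of them made no link, with partners still standing by. So, she says, second end groups do not keep.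

In autumn, she reckons, the feed first has to match the impurity, which takes until 1.50 min. Second end groups would sit that long while the incoming first end groups go to the impurity. Thursday's first end groups also read 16% at 1.50 min and 11% at the end, with links unchanged within the scatter, so, she says, waiting costs them too. She puts winter at the top, near Sunday's reading, autumn far down, and spring and summer between.

The forecast is the balancer's: spring 48%, autumn 47%, winter 47%, summer 48%, highest all alike. Its ground: “Second end groups stay in excess of what survives, so links are set by stoichiometry, not by the order of addition.”

The simulation gives spring 40.6%, autumn 15.8%, winter 47.1%, summer 42.0%, highest winter.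

    second end groups → decomposed reagent (k = 0.0140 s⁻¹)
    first end groups + protic impurity → quenched substrate (k = 290 L mol⁻¹ s⁻¹)
    2 first end groups → self-condensation product (k = 0.650 L mol⁻¹ s⁻¹)
    first end groups + second end groups → links (k = 18.0 L mol⁻¹ s⁻¹)

The balance keeps winter, where everything goes in together and its 47% stands. Autumn's link share is 15.8%, below Thursday's 66.0%. Take the turning of second end groups into decomposed reagent out of winter and autumn, and the gap of winter over autumn goes from 31 percentage points to −1 point. In the neighbour flask, like winter but with impurity at 1.26 equiv, first end groups end at 0% and the link share is 7.69%.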